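**Plan**

1. Retrosynthesis: remove the three silyl ethers, cut the stilbene at the ring A C–C(vinyl) bond (Heck), return C9 to the aldehyde level, then cut both C–O bonds of the dioxane ring B: first the ring-closing bond between the middle oxygen O4 of ring A and C8, then the bond between the outer oxygen O3 and the benzylic carbon C7.
2. Forward: 5-iodopyrogallol is oxidized in the flask to its 3-hydroxy-o-quinone, which a chiral secondary amine joins to silyl-protected sinapaldehyde. O3 adds to C7, then the enamine carbon C8 closes ring B on O4. NaBH4 gives the C9 alcohol, a Heck reaction attaches the resorcinol styrene, and fluoride frees the phenols.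
3. Enabling feature: ring A is a pyrogallol (O3, O4, O5 on adjacent carbons, O5 a free hydroxyl next to the ring oxygen O4). It can therefore be raised to an o-quinone in which O3 is an acidic nucleophile and O4 an electrophile, while C7–C8–C9 in its enal form has C7 electrophilic and C8 nucleophilic under amine catalysis.
4. Stereochemistry: C7 (S) comes from the (R)-diarylprolinol silyl ether catalyst in the oxa-Michael step. C8 (S, trans to the aryl group) follows from C7 in the ring closure and by equilibration of the aldehyde. The E-alkene comes from the Heck reaction.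

Key step: step 3

Remark: the catalyst enantiomer is assigned from the steric shielding model of diarylprolinol silyl ether iminium ions; should the sense be opposite, the (S)-amine is used instead.

**Step 1**
Reactants: 1 5-iodo-1,2,3-trimethoxybenzene
Product: 2 5-iodobenzene-1,2,3-triol
Conditions: BBr3 (3.5 equiv), CH2Cl2, −78 °C to rt, argon; then H2O
Reagents that add atoms: none
Why: BBr3 demethylation cleaves the three aryl methyl ethers without touching the aryl iodide; no stereocenter is involved.

**Step 2**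
Reactants: 3 (2E)-3-(4-hydroxy-3,5-dimethoxyphenyl)prop-2-enal (sinapaldehyde)
Product: 4 (2E)-3-[4-(tert-butyldimethylsilyloxy)-3,5-dimethoxyphenyl]prop-2-enal
Conditions: TBSCl, imidazole, DMF, rt
Reagents that add atoms: tert-butyldimethylsilyl chloride, CC(C)(C)[Si](C)(C)Cl
Why: Imidazole-mediated O-silylation masks the acidic, oxidizable phenol so that the enal forms an electrophilic iminium ion and is not attacked by the quinone in step 3.

**Step 3**
Reactants: 2 5-iodobenzene-1,2,3-triol; 4 (2E)-3-[4-(tert-butyldimethylsilyloxy)-3,5-dimethoxyphenyl]prop-2-enal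
Product: 8 (2S,3S)-2-[4-(tert-butyldimethylsilyloxy)-3,5-dimethoxyphenyl]-3-(hydroxymethyl)-7-iodo-2,3-dihydro-1,4-benzodioxin-5-ol, via hydroxyquinone 5 (not isolated), via enamine adduct 6 (not isolated), via trans aldehyde 7 (not isolated)
Conditions: (a) o-chloranil (1.0 equiv), Et2O–CH2Cl2, −40 °C, argon; (b) 4 (1.2 equiv), (R)-2-{bis[3,5-bis(trifluoromethyl)phenyl](trimethylsilyloxy)methyl}pyrrolidine (20 mol%), CH2Cl2, −30 to −10 °C; (c) NaBH4, MeOH, −20 to 0 °C
Reagents that add atoms: none
Why: Proposed new method: o-chloranil dehydrogenates pyrogallol 2 to the 3-hydroxy-o-quinone 5 (a known oxidation), whose acidic outer oxygen adds in an oxa-Michael step to C7 of the iminium ion formed from enal 4 and the amine, and the enamine 6 so formed attacks with its carbon C8 the adjacent, electrophilic middle quinone oxygen, which forms the O–C8 bond, re-aromatizes ring A to the free phenol and, after hydrolysis, returns the amine and gives aldehyde 7 for reduction in the same flask. The closest known reaction types are the amine-catalyzed epoxidation of enals with H2O2 (oxa-Michael addition followed by attack of the enamine carbon on an electrophilic oxygen) and the enamine α-aryloxylation of aldehydes by tetrahalo-o-quinones. Ring B closes by a 6-endo-trig attack of the exocyclic enamine carbon on the carbonyl oxygen. C7 is controlled by the catalyst, whose bulky diaryl(silyloxy)methyl group shields one face of the E-iminium ion so that the (R)-amine should give (S)-C7, and C8 is controlled by C7 through an A(1,3)-minimized closure and through amine-mediated equilibration of the epimerizable α-aryloxy aldehyde to the trans isomer before NaBH4 is added. The step needs O- and not C-alkylation of the ambident hydroxyquinone and one regiochemistry of annulation: the iodine flanks and hinders both nucleophilic ring carbons while the reversible O-adduct is drained by the fast aromatizing closure, and the polarity of 5 (outer oxygen nucleophilic, middle oxygen electrophilic) matched to that of the enal (C7 electrophilic, C8 nucleophilic) fixes which oxygen meets which carbon.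

**Step 4**
Reactants: 9 3,5-dihydroxybenzaldehyde
Product: 10 3,5-bis(tert-butyldimethylsilyloxy)benzaldehyde
Conditions: TBSCl (2.4 equiv), imidazole, DMF, rt
Reagents that add atoms: tert-butyldimethylsilyl chloride, CC(C)(C)[Si](C)(C)Cl
Why: Imidazole-mediated O-silylation of both phenols gives ethers that should survive the Wittig and Heck steps and leave with fluoride at the end.

**Step 5**
Reactants: 10 3,5-bis(tert-butyldimethylsilyloxy)benzaldehyde
Product: 11 3,5-bis(tert-butyldimethylsilyloxy)styrene
Conditions: Ph3PCH3Br, KOtBu, THF, 0 °C to rt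
Reagents that add atoms: methyltriphenylphosphonium bromide, C[P+](c1ccccc1)(c1ccccc1)c1ccccc1.[Br-]
Why: Wittig methylenation of the aldehyde with the non-stabilized ylide gives the terminal styrene.

**Step 6**
Reactants: 8 (2S,3S)-2-[4-(tert-butyldimethylsilyloxy)-3,5-dimethoxyphenyl]-3-(hydroxymethyl)-7-iodo-2,3-dihydro-1,4-benzodioxin-5-ol; 11 3,5-bis(tert-butyldimethylsilyloxy)styrene
Product: 12 (2S,3S)-7-{(E)-2-[3,5-bis(tert-butyldimethylsilyloxy)phenyl]ethenyl}-2-[4-(tert-butyldimethylsilyloxy)-3,5-dimethoxyphenyl]-3-(hydroxymethyl)-2,3-dihydro-1,4-benzodioxin-5-ol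
Conditions: Pd(OAc)2 (5 mol%), P(o-tol)3 (12 mol%), Et3N, DMF, 80 °C, argon
Reagents that add atoms: none
Why: Mizoroki–Heck arylation of the styrene at its terminal carbon, in which syn-carbopalladation and syn-β-hydride elimination should give the E-stilbene while the free phenol, the alcohol and both dioxane stereocenters are untouched.

**Step 7**
Reactants: 12 (2S,3S)-7-{(E)-2-[3,5-bis(tert-butyldimethylsilyloxy)phenyl]ethenyl}-2-[4-(tert-butyldimethylsilyloxy)-3,5-dimethoxyphenyl]-3-(hydroxymethyl)-2,3-dihydro-1,4-benzodioxin-5-ol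
Product: 13 (2S,3S)-7-[(E)-2-(3,5-dihydroxyphenyl)ethenyl]-2-(4-hydroxy-3,5-dimethoxyphenyl)-3-(hydroxymethyl)-2,3-dihydro-1,4-benzodioxin-5-ol (target)
Conditions: TBAF (4 equiv), AcOH (4 equiv), THF, 0 °C to rt, argon
Reagents that add atoms: none
Why: Fluoride-mediated desilylation cleaves the three aryl silyl ethers, and the acetic acid buffer keeps the phenols protonated so that the stilbene and the two stereocenters should not be affected.

**Compound list**

1 | 5-iodo-1,2,3-trimethoxybenzene | COc1cc(I)cc(OC)c1OC | starting material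
2 | 5-iodobenzene-1,2,3-triol | Oc1cc(I)cc(O)c1O | intermediate
3 | (2E)-3-(4-hydroxy-3,5-dimethoxyphenyl)prop-2-enal (sinapaldehyde) | COc1cc(/C=C/C=O)cc(OC)c1O | starting material
4 | (2E)-3-[4-(tert-butyldimethylsilyloxy)-3,5-dimethoxyphenyl]prop-2-enal | COc1cc(/C=C/C=O)cc(OC)c1O[Si](C)(C)C(C)(C)C | intermediate
5 | 3-hydroxy-5-iodocyclohexa-3,5-diene-1,2-dione (not isolated) | OC1=CC(I)=CC(=O)C1=O | intermediate
6 | 3-{[(1R,2E)-1-[4-(tert-butyldimethylsilyloxy)-3,5-dimethoxyphenyl]-3-[(2R)-2-{bis[3,5-bis(trifluoromethyl)phenyl](trimethylsilyloxy)methyl}pyrrolidin-1-yl]prop-2-en-1-yl]oxy}-5-iodocyclohexa-3,5-diene-1,2-dione (not isolated; same spatial arrangement at the benzylic carbon as in 8, the descriptor changes with the ranking) | COc1cc([C@@H](/C=C/N2CCC[C@@H]2C(O[Si](C)(C)C)(c2cc(C(F)(F)F)cc(C(F)(F)F)c2)c2cc(C(F)(F)F)cc(C(F)(F)F)c2)OC2=CC(I)=CC(=O)C2=O)cc(OC)c1O[Si](C)(C)C(C)(C)C | intermediate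
7 | (2R,3S)-3-[4-(tert-butyldimethylsilyloxy)-3,5-dimethoxyphenyl]-8-hydroxy-6-iodo-2,3-dihydro-1,4-benzodioxine-2-carbaldehyde (trans; not isolated) | COc1cc([C@@H]2Oc3cc(I)cc(O)c3O[C@H]2C=O)cc(OC)c1O[Si](C)(C)C(C)(C)C | intermediate
8 | (2S,3S)-2-[4-(tert-butyldimethylsilyloxy)-3,5-dimethoxyphenyl]-3-(hydroxymethyl)-7-iodo-2,3-dihydro-1,4-benzodioxin-5-ol (trans) | COc1cc([C@@H]2Oc3cc(I)cc(O)c3O[C@H]2CO)cc(OC)c1O[Si](C)(C)C(C)(C)C | intermediate
9 | 3,5-dihydroxybenzaldehyde | O=Cc1cc(O)cc(O)c1 | starting material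
10 | 3,5-bis(tert-butyldimethylsilyloxy)benzaldehyde | O=Cc1cc(O[Si](C)(C)C(C)(C)C)cc(O[Si](C)(C)C(C)(C)C)c1 | intermediate
11 | 3,5-bis(tert-butyldimethylsilyloxy)styrene | C=Cc1cc(O[Si](C)(C)C(C)(C)C)cc(O[Si](C)(C)C(C)(C)C)c1 | intermediate
12 | (2S,3S)-7-{(E)-2-[3,5-bis(tert-butyldimethylsilyloxy)phenyl]ethenyl}-2-[4-(tert-butyldimethylsilyloxy)-3,5-dimethoxyphenyl]-3-(hydroxymethyl)-2,3-dihydro-1,4-benzodioxin-5-ol | COc1cc([C@@H]2Oc3cc(/C=C/c4cc(O[Si](C)(C)C(C)(C)C)cc(O[Si](C)(C)C(C)(C)C)c4)cc(O)c3O[C@H]2CO)cc(OC)c1O[Si](C)(C)C(C)(C)C | intermediate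
13 | (2S,3S)-7-[(E)-2-(3,5-dihydroxyphenyl)ethenyl]-2-(4-hydroxy-3,5-dimethoxyphenyl)-3-(hydroxymethyl)-2,3-dihydro-1,4-benzodioxin-5-ol | COc1cc([C@@H]2Oc3cc(/C=C/c4cc(O)cc(O)c4)cc(O)c3O[C@H]2CO)cc(OC)c1O | target

**Step count and risks**

Total step count: 7. Longest linear sequence: 4 steps (steps 1, 3, 6, 7).

Steps most likely to fail:

1. Step 3 (proposed new method). The ambident hydroxyquinone may alkylate irreversibly through a ring carbon instead of through oxygen. The amine may be consumed by conjugate addition to the quinone, and the hydroxyquinone may condense with itself. The enantiomeric purity may erode through reversible ring opening (retro-oxa-Michael) of aldehyde 7 before reduction.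
   The fallback uses known chemistry, sets out from 4 and 2 and returns at 8, closing the same O–C8 bond by a classical epoxide opening. Luche reduction of 4 (NaBH4, CeCl3·7H2O, MeOH, 0 °C) would give (2E)-3-[4-(tert-butyldimethylsilyloxy)-3,5-dimethoxyphenyl]prop-2-en-1-ol F1. Sharpless asymmetric epoxidation (Ti(OiPr)4, D-(−)-diisopropyl tartrate, t-BuOOH, 4 Å molecular sieves, CH2Cl2, −20 °C) would convert it into the (2R,3R)-epoxy alcohol F2. In parallel, 2 would be masked on its two adjacent oxygens as the cyclic orthoformate 2-ethoxy-6-iodo-1,3-benzodioxol-4-ol F3 (HC(OEt)3, Amberlyst 15, toluene, reflux), which leaves only the outer hydroxyl free. Titanium-assisted opening of F2 at its benzylic carbon by F3 (Ti(OiPr)4, toluene, rt to 50 °C) should give, with inversion at C7, the (2R,3S)-diol F4. Selective sulfonylation of the primary hydroxyl (TsCl, Bu2SnO cat., Et3N, CH2Cl2) would give the tosylate F5, and DBU would close it to the terminal epoxide F6 with retention at C8. Mild hydrolysis of the orthoformate (PPTS, wet THF, then NaHCO3, MeOH) would free the catechol F7. Its middle phenoxide (DBU, MeCN, 40 °C) should open the epoxide in a 6-exo-tet mode with inversion at C8 to give 8.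
2. Step 6. Oxidative addition into the electron-rich aryl iodide that carries a free phenol may be sluggish. Insertion may occur in part at the internal alkene carbon, and silyl groups may be lost on prolonged heating with amine.
   The fallback sets out from 11 and returns at 12. Cross-metathesis of 11 with vinylboronic acid pinacol ester (second-generation Grubbs catalyst, CH2Cl2, 40 °C) would give the (E)-styrylboronic ester F8. Suzuki–Miyaura coupling of F8 with 8 (Pd(dppf)Cl2, K3PO4, THF–H2O, 50 °C) should then give 12 with retention of the E geometry and no regiochemical ambiguity.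
3. Step 7. Cleavage of the hindered silyl ether between the two methoxy groups may be slow, and the long exposure to fluoride may cause air oxidation or E/Z isomerization of the free polyphenolic stilbene.
   The fallback changes the order of events, sets out from 8 and returns at 13. The hindered silyl ether would be removed first, while no stilbene is present (TBAF, AcOH, THF), to give the triol (2S,3S)-2-(4-hydroxy-3,5-dimethoxyphenyl)-3-(hydroxymethyl)-7-iodo-2,3-dihydro-1,4-benzodioxin-5-ol F9. Heck coupling of F9 with 11 under the conditions of step 6 would give the stilbene F10, which carries only the two unhindered resorcinol silyl ethers. These should fall off under nearly neutral conditions (KHF2, MeOH, rt) to give 13.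

**Further compounds**

F1 | step 3 | (2E)-3-[4-(tert-butyldimethylsilyloxy)-3,5-dimethoxyphenyl]prop-2-en-1-ol | COc1cc(/C=C/CO)cc(OC)c1O[Si](C)(C)C(C)(C)C
F2 | step 3 | [(2R,3R)-3-[4-(tert-butyldimethylsilyloxy)-3,5-dimethoxyphenyl]oxiran-2-yl]methanol | OC[C@H]1O[C@@H]1c1cc(OC)c(O[Si](C)(C)C(C)(C)C)c(OC)c1
F3 | step 3 | 2-ethoxy-6-iodo-1,3-benzodioxol-4-ol | CCOC1Oc2cc(I)cc(O)c2O1
F4 | step 3 | (2R,3S)-3-[4-(tert-butyldimethylsilyloxy)-3,5-dimethoxyphenyl]-3-[(2-ethoxy-6-iodo-1,3-benzodioxol-4-yl)oxy]propane-1,2-diol | COc1cc([C@@H]([C@H](O)CO)Oc2cc(I)cc3OC(OCC)Oc23)cc(OC)c1O[Si](C)(C)C(C)(C)C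
F5 | step 3 | (2R,3S)-3-[4-(tert-butyldimethylsilyloxy)-3,5-dimethoxyphenyl]-3-[(2-ethoxy-6-iodo-1,3-benzodioxol-4-yl)oxy]-2-hydroxypropyl 4-methylbenzenesulfonate | COc1cc([C@@H]([C@H](O)COS(=O)(=O)c2ccc(C)cc2)Oc2cc(I)cc3OC(OCC)Oc23)cc(OC)c1O[Si](C)(C)C(C)(C)C
F6 | step 3 | 4-{(S)-[4-(tert-butyldimethylsilyloxy)-3,5-dimethoxyphenyl][(2R)-oxiran-2-yl]methoxy}-2-ethoxy-6-iodo-1,3-benzodioxole | COc1cc([C@@H]([C@H]2CO2)Oc2cc(I)cc3OC(OCC)Oc23)cc(OC)c1O[Si](C)(C)C(C)(C)C
F7 | step 3 | 3-{(S)-[4-(tert-butyldimethylsilyloxy)-3,5-dimethoxyphenyl][(2R)-oxiran-2-yl]methoxy}-5-iodobenzene-1,2-diol | COc1cc([C@@H]([C@H]2CO2)Oc2cc(I)cc(O)c2O)cc(OC)c1O[Si](C)(C)C(C)(C)C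
F8 | step 6 | 2-{(E)-2-[3,5-bis(tert-butyldimethylsilyloxy)phenyl]ethenyl}-4,4,5,5-tetramethyl-1,3,2-dioxaborolane | CC1(C)OB(/C=C/c2cc(O[Si](C)(C)C(C)(C)C)cc(O[Si](C)(C)C(C)(C)C)c2)OC1(C)C
F9 | step 7 | (2S,3S)-2-(4-hydroxy-3,5-dimethoxyphenyl)-3-(hydroxymethyl)-7-iodo-2,3-dihydro-1,4-benzodioxin-5-ol | COc1cc([C@@H]2Oc3cc(I)cc(O)c3O[C@H]2CO)cc(OC)c1O
F10 | step 7 | (2S,3S)-7-{(E)-2-[3,5-bis(tert-butyldimethylsilyloxy)phenyl]ethenyl}-2-(4-hydroxy-3,5-dimethoxyphenyl)-3-(hydroxymethyl)-2,3-dihydro-1,4-benzodioxin-5-ol | COc1cc([C@@H]2Oc3cc(/C=C/c4cc(O[Si](C)(C)C(C)(C)C)cc(O[Si](C)(C)C(C)(C)C)c4)cc(O)c3O[C@H]2CO)cc(OC)c1O
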